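The numbers in the tables were generated by integration for substances that don't exist, and the scatter is random.

Watch the rate of this flask, not its contents, and treat X as a lag settling towards a level.

| setting | alpha | theta | flask |
|---|---|---|---|
| X | 2.0 × 10⁻⁴ M | 2.0 × 10⁻⁴ M | 2.0 × 10⁻⁴ M |
| Z | 20 µM | 30 µM | 20 µM |
| remark | the very flask that is asked about, followed so far | run made earlier |  |
| time |  |  | 5.0 min |

alpha run (percent of the X charged)

| time / s | D / % | X / % |
|---|---|---|
| 10.0 | 3.4 | 96.6 |
| 15.0 | 3.4 | 95.0 |
| 25.0 | 7.3 | 92.2 |

theta run (percent of the X charged)

| time / min | D / % | X / % |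
|---|---|---|
| 0.250 | 6.1 | 93.8 |
| 0.417 | 8.1 | 90.8 |
| 0.667 | 13.4 | 86.4 |
| 1.00 | 19.0 | 81.0 |
| 1.50 | 25.5 | 73.9 |
| 2.50 | 39.0 | 61.9 |
| 4.00 | 52.3 | 48.8 |

(each reading ± 0.5 percentage points)

- the average divides the monomer in chains by the number of chains begun, living and dead together
- what may be going on: 2 Z -> L; D + E -> X + E; X + E -> D + E; X + Z -> E + D
- the earlier runs do not show the number of chains; that part of a forecast is a guess

1. whether the average number of monomer units in a chain (chains begun, living or dead) reaches 8.0 by 5.0 min (yes / no)
2. average number of monomer units in a chain (chains begun, living or dead) at 5.0 min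

I began with the theta run, which ran longer than alpha. X fell at 0.190 min⁻¹ of its charge up to 1.00 min, but at 0.0873 min⁻¹ between 2.50 min and 4.00 min, slower by a factor of 2.18. I drew a straight line through these two rates against the mean X of each stretch, and it reached zero at 25.4% of the charge. I called this reading the floor, the level of X at which the net rate vanishes. In the listed steps E serves both the forward and the backward step, so I carried the floor unchanged to alpha, the asked flask.

Alpha started at 0.187 min⁻¹. Divided by the excess of X over the floor, this gave 0.265 min⁻¹, a pseudo-first-order decay of that excess with a half-life of 2.62 min. By 5.0 min I reckoned the slowing at a factor of 0.266, which put X near 45.3%.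

At that X the length needed fewer than 13.7 µM of chains. The same reckoning for theta gave 0.292 min⁻¹, which was 1.10 times alpha's for 1.50 times the Z. So I guessed that part of the Z began no chain, and I answered yes.

The forecast, which differed from me, gave no and 6.2, saying “Chain count is the guess”.

The flask gave yes and 16.9, reaching the wanted length at 1.69 min.

    2 Z → L (k = 8300 M⁻¹ s⁻¹)
    D + E → X + E, rate k2*[E] as long as [D] is above zero (k = 0.0280 s⁻¹)
    X + E → D + E, rate k3*[E]*[X] (k = 620 M⁻¹ s⁻¹)
    X + Z → E + D (k = 270 M⁻¹ s⁻¹)

At 5.00 min this flask held X at 46.5%, and D was being made 2.06 times faster than it was used up, each step taken net. The forward step goes with X and the backward step does not, so I set that ratio beside X over my floor, which came to 1.83. By 50.0 min X in this flask stood at 22.6%.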